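(The readings come from a simulation for substances that don't exist, and the scatter is random.)

E, counted in percent of the X charged, rose and then fell in dusk, midnight and dawn, while in winter it rose and stayed near 52%, so I asked how far along its curve a flask stands at its asked time.

| setting | dusk | winter | midnight | dawn | Monday's | Sunday's | Wednesday's | Thursday's |
|---|---|---|---|---|---|---|---|---|
| X | 0.050 M | 0.050 M | 0.050 M | 0.025 M | 0.050 M | 0.050 M (fed, over 4.00 min) | 0.050 M | 0.050 M |
| Q | 1.5 equiv | 1 equiv | 2.2 equiv | 1.5 equiv | 1.50 equiv | 1.50 equiv | 1.50 equiv (fed, over 4.00 min) | 1.50 equiv |
| remark | run made earlier | run made earlier | run made earlier | run made earlier | everything together in a closed stirred flask, run for 8.0 min | a stirred flask in which X is dosed at a steady rate over 4.00 min without added volume, worked up at 8.0 min | a stirred flask in which Q is dosed at a steady rate over 4.00 min without added volume, worked up at 8.0 min | one stirred flow tank at steady state, fed with the mixture as stated, mean residence time 8.0 min |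
| time |  |  |  |  | 8.0 min | 8.0 min | 8.0 min |  |

| run | time / min | E / % |
|---|---|---|
| dusk | 0.250 | 40 |
| dusk | 0.667 | 47 |
| dusk | 1.33 | 55 |
| dusk | 2.00 | 49 |
| dusk | 3.00 | 46 |
| dusk | 4.00 | 44 |
| dusk | 5.00 | 45 |
| winter | 0.667 | 48 |
| winter | 1.33 | 49 |
| winter | 2.00 | 51 |
| winter | 3.00 | 53 |
| winter | 4.00 | 51 |
| winter | 5.00 | 52 |
| midnight | 0.667 | 44 |
| midnight | 1.33 | 36 |
| midnight | 2.00 | 28 |
| midnight | 3.00 | 21 |
| midnight | 4.00 | 15 |
| midnight | 5.00 | 15 |
| dawn | 0.417 | 35 |
| dawn | 1.33 | 54 |
| dawn | 2.00 | 53 |
| dawn | 3.00 | 52 |
| dawn | 5.00 | 46 |

(each reading ± 2 percentage points)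

- the stated concentrations are those of everything mixed, before any reaction; amounts are the same in each set-up
- the feed brings no volume worth counting
- the earlier runs were made in a closed, stirred flask
- a reading or a percentage of E counts all its forms, free or not

* the set-up with the highest amount of E at the outlet or at the end, in percent of the X put in ("none" if the first two lie within 2 percentage points) (Monday's / Sunday's / Wednesday's / Thursday's / none)
* amount of E at the outlet or at the end, in percent of the X put in, Monday's
* amount of E at the outlet or at the end, in percent of the X put in, Sunday's
* amount of E at the outlet or at the end, in percent of the X put in, Wednesday's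
* amount of E at the outlet or at the end, in percent of the X put in, Thursday's

In dusk, E read 40% at 0.250 min, a mean slope of 1.60 /min of the charge over that first stretch, which is a chord and not the starting slope. The readings then went to 47% at 0.667 min, crested at a reading of 55% at 1.33 min, and came down to 44% at 4.00 min and 45% at 5.00 min. Midnight also read 15% and 15% at those two times.

If E is made and lost in encounters of two partners, then at fixed equivalents a curve should depend on X charge times time. I therefore took as my measure the slowing contact 12.0 M·s, the product of charge and time at which dusk's readings had come within their scatter of each other, though a slow fall may hide under that scatter. Dawn supported this: at 5.00 min it had the contact of dusk at 2.50 min, and it read 46%, where dusk read 49% and 46% on either side of that time.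

Monday's has dusk's recipe and reaches 24.0 M·s, twice the slowing contact, so I took the mean of dusk's last two readings, 44.5%, as my level for it, an upper mark, since those two readings cannot show a slow fall. In both fed flasks, the time after the feed gives 12.0 M·s, about the slowing contact.

The forecast said 40% for Monday's, lower than my level, with 35% for Sunday's, 44% for Wednesday's and 38% for Thursday's. It named Wednesday's best, since “Wednesday's feed keeps Q starved until X is gone”.

Wednesday's came out best at 43.8%, more than Monday's 40.5%, Sunday's 34.2% and Thursday's 33.1%.

    X + Q → E (k = 0.830 /M/s)
    Q + E → J (k = 0.260 /M/s)
    X + 2 Q → L (k = 3.90 /M²/s)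
    X + E ⇌ D, settled at all times (K = 17.0 /M)

After its feed ended, through about one slowing contact, Wednesday's E went from 55.1% to 43.8%. The neighbour of Wednesday's charged with 0.013 M of X got about half the slowing contact in 8.0 min, and it ended with 55.3% of E and 19.3% of its Q still unbound.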